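The one ratio to follow in this flask, with the clock left out, is monomer in chains over free monomer taken up so far.

| setting | midnight | spring | flask |
|---|---|---|---|
| free monomer | 0.16 M (fed, over 30 s) | 0.16 M (fed, over 30 s) | 0.16 M (fed, over 30 s) |
| transfer agent | 0.048 M | 0.024 M | 0.0480 M |
| initiator | 1.9 mM | 1.9 mM | 1.9 mM |
| remark | the very flask that is asked about, followed so far; the fed solution adds 0.10 times the starting volume | run made earlier; the fed solution adds 0.10 times the starting volume | the fed solution adds 0.10 times the starting volume |
| time |  |  | 5.0 min |

midnight run (percent of the free monomer charged)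

| time / s | monomer in chains / % | free monomer / % |
|---|---|---|
| 10.0 | 3 | 28 |
| 12.0 | 4 | 32 |
| 25.0 | 9 | 72 |

spring run (percent of the free monomer charged)

| time / min | monomer in chains / % | free monomer / % |
|---|---|---|
| 0.417 | 10 | 73 |
| 1.33 | 37 | 49 |
| 2.50 | 41 | 24 |
| 4.00 | 40 | 16 |
| 5.00 | 42 | 12 |

(each reading ± 2 percentage points)

- charges are per starting volume, the dose included; the dosed solution carries all of it
- what was read earlier has a scatter of 2 percentage points, one standard deviation
- percentages count the whole charge, also what has not yet gone in

- time, not beyond 5.0 min, at which the flask holds most monomer in chains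
- the amount of monomer in chains, in percent of the free monomer charged, at that time
- the first time at which monomer in chains reaches 21 %, in the same percent, in min

The spring flask, at 1.33 min, has taken up 51.0 % of its charge and holds 37 % in chains. That gives a kept share, the selectivity of the uptake, of 72.5 %, as a reading. By 5.00 min the spring flask reads 47.7 %, with chains flat and free monomer still falling.

The midnight flask, which is the flask asked about, has taken up 11.3 % by 25.0 s, and it carries twice the transfer agent of spring. My own reckoning assumes that the flask reaches an uptake of 49.7 %, which is 11.3 % plus half of the further uptake that spring shows by 5.00 min. On that assumption, spring's share near that uptake gives 36.0 % as the upper end of my bracket for the peak, and its late share gives 23.7 % as the lower end.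

The forecast gives 25 % at 1.6 min, and 21 % at 0.87 min, assuming “doubling the agent doubles both the rate constant and the limit”. Its peak stands above the lower end of that bracket.

    free monomer + initiator → living end + monomer in chains (k = 9.95 M⁻¹ s⁻¹)
    free monomer + living end → monomer in chains + living end, rate k2*[living end]*[free monomer] (k = 7.43 M⁻¹ s⁻¹)
    living end + transfer agent → dead chain (kL = 0.354 M⁻¹ s⁻¹)
    free monomer + monomer in chains → side product (k = 0.0595 M⁻¹ s⁻¹)
    2 initiator ⇌ resting dimer (K = 575 M⁻¹, k = 19.9 M⁻¹ s⁻¹)
    free monomer → decomposition product (k = 5.54 × 10⁻⁵ s⁻¹)

The flask peaks at 29.5 % at 1.99 min, inside the bracket, and first reaches 21 % at 0.817 min. Side product stands at 24.6 % at that peak. The kept share of the flask is then 54.2 %, between spring's readings of 72.5 % and 47.7 %, and it falls to 29.3 % by 5.00 min. With 0.040 M of free monomer and the other charges unchanged, the kept share at 5.00 min is 65.9 %.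

All runs stem from a simulated flask for an exercise, and the scatter is random.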